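**Plan**

- Retrosynthesis: the exocyclic C11=C13 bond is masked as a Mannich base and the C14 methacrylate is taken back to a tert-butyl ester. The ring bond C8–C9 is cut next, then C1–C10 (Morita–Baylis–Hillman), C4=C5 (Wittig), and C7–C8 with C11–C13 (conjugate addition and Mannich trapping on a butenolide).
- Enabling feature: in the ten-membered carbocycle, C9 is the allylic CH2 of the unit C9–C10(C14–O)=C1, a latent Baylis–Hillman acetate of an acrylate. C8 is a carbinol carbon, a latent aldehyde ketyl. A ketyl radical addition with loss of the C1 acetate therefore closes the ring and creates the C8–OH and the C1=C10 bond together.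
- Forward order: lactone ring first (chiral-pool butenolide), then chain C5 to C1 by Wittig, then the C9/C10/C14 acrylate by Morita–Baylis–Hillman, then the ten-membered ring by SmI2, then ester adjustment and unmasking of the methylene lactone.
- Stereochemistry: C6 comes from (S)-5-(hydroxymethyl)furan-2(5H)-one; C7 from anti conjugate addition; C8 from the ring closure (substrate control by C7). The C4=C5 geometry comes from the E-selective Wittig reaction and the C1=C10 geometry from the elimination in the ring closure, where both C1 epimers converge.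

Key step: step 12

Remark on the chemistry: germacrane numbering is used for all intermediates (C1–C10 ring carbons, C11 and C12 lactone alpha-carbon and carbonyl, C13 on C11, C14 on C10, C15 on C4). Both ring double bonds of the target are E by the CIP rules and cis along the ring path.

**Step 1**
Reactants: 1 2-(3-chloropropyl)-1,3-dioxolane
Product: 2 [3-(1,3-dioxolan-2-yl)propyl]triphenylphosphonium iodide
Conditions: PPh3, NaI, MeCN, reflux, 48 h
Reagents that add atoms: triphenylphosphine, c1ccc(cc1)P(c1ccccc1)c1ccccc1; sodium iodide, [Na+].[I-]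
Why: SN2 displacement by the phosphine on the primary halide, accelerated by in situ Finkelstein exchange, should give the phosphonium salt without touching the acetal.

**Step 2**
Reactants: 2 [3-(1,3-dioxolan-2-yl)propyl]triphenylphosphonium iodide
Product: 3 4-(1,3-dioxolan-2-yl)-2-(triphenyl-λ5-phosphanylidene)butanal
Conditions: KOt-Bu (2 equiv), THF, 0 °C; HCO2Et, 0 °C to rt
Reagents that add atoms: ethyl formate, CCOC=O
Why: The non-stabilised ylide is C-formylated by the formate and the acylphosphonium ion is deprotonated in situ to the stabilised alpha-formyl ylide (ylide acylation).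

**Step 3**
Reactants: 4 (S)-5-(hydroxymethyl)furan-2(5H)-one
Product: 5 (S)-5-[(triethylsilyloxy)methyl]furan-2(5H)-one
Conditions: Et3SiCl, imidazole, CH2Cl2, 0 °C
Reagents that add atoms: chlorotriethylsilane, CC[Si](Cl)(CC)CC
Why: Standard silylation of the primary alcohol; the triethylsilyl ether should survive the organolithium step and can be oxidised directly in step 5.

**Step 4**
Reactants: 5 (S)-5-[(triethylsilyloxy)methyl]furan-2(5H)-one; 6 bis(phenylsulfanyl)methane
Product: 8 (3R,4S,5S)-4-[bis(phenylsulfanyl)methyl]-3-[(dimethylamino)methyl]-5-[(triethylsilyloxy)methyl]oxolan-2-one, via lithium lactone enolate 7 (not isolated)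
Conditions: 6, n-BuLi, THF/HMPA, 0 to −78 °C; 5, −78 °C; then CH2=NMe2+ I−, −78 to 0 °C
Reagents that add atoms: N,N-dimethylmethyleneiminium iodide (Eschenmoser's salt), C=[N+](C)C.[I-]
Why: The sulfur-stabilised carbanion should add 1,4 anti to the silyloxymethyl group, which sets C7 trans to C6, and the enolate is trapped by the iminium ion anti to the new substituent (tandem conjugate addition and Mannich reaction), the C11 configuration being of no consequence because C11 becomes sp2 in step 17.

**Step 5**
Reactants: 8 (3R,4S,5S)-4-[bis(phenylsulfanyl)methyl]-3-[(dimethylamino)methyl]-5-[(triethylsilyloxy)methyl]oxolan-2-one; 3 4-(1,3-dioxolan-2-yl)-2-(triphenyl-λ5-phosphanylidene)butanal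
Product: 10 (2E)-2-[2-(1,3-dioxolan-2-yl)ethyl]-3-{(2R,3S,4R)-3-[bis(phenylsulfanyl)methyl]-4-[(dimethylamino)methyl]-5-oxooxolan-2-yl}prop-2-enal, via lactone aldehyde 9 (not isolated)
Conditions: (COCl)2, DMSO, CH2Cl2, −78 to −30 °C; Et3N, −78 to 0 °C; then 3, rt to 40 °C, 16 h
Reagents that add atoms: none
Why: Under Swern conditions a primary triethylsilyl ether is oxidised directly to the aldehyde, and the alpha-substituted formyl ylide should give the enal with the formyl group trans to C6 (E-selective Wittig reaction of a stabilised ylide), which is the C4=C5 geometry of the target.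

**Step 6**
Reactants: 10 the enal of step 5
Product: 11 (2E)-2-[2-(1,3-dioxolan-2-yl)ethyl]-3-{(2R,3S,4R)-3-[bis(phenylsulfanyl)methyl]-4-[(dimethylamino)methyl]-5-oxooxolan-2-yl}prop-2-en-1-ol
Conditions: NaBH4, CeCl3·7H2O, MeOH, −40 to 0 °C
Reagents that add atoms: none
Why: Luche reduction delivers hydride 1,2 to the enal and should leave the lactone, the acetal and the dithioacetal untouched.

**Step 7**
Reactants: 11 the allylic alcohol of step 6
Product: 12 (2E)-2-[2-(1,3-dioxolan-2-yl)ethyl]-3-{(2R,3S,4R)-3-[bis(phenylsulfanyl)methyl]-4-[(dimethylamino)methyl]-5-oxooxolan-2-yl}prop-2-en-1-yl acetate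
Conditions: Ac2O, pyridine, DMAP (cat.), CH2Cl2, 0 °C to rt
Reagents that add atoms: acetic anhydride, CC(=O)OC(C)=O
Why: Acylation of the primary allylic alcohol installs the C15 acetate of the target early, and no later step uses a reagent that is meant to cleave esters.

**Step 8**
Reactants: 12 the acetate of step 7
Product: 13 (4E)-4-(acetoxymethyl)-5-{(2R,3S,4R)-3-[bis(phenylsulfanyl)methyl]-4-[(dimethylamino)methyl]-5-oxooxolan-2-yl}pent-4-enal
Conditions: 1 M aq. HCl, THF, rt; NaHCO3 work-up
Reagents that add atoms: water, O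
Why: Aqueous acid hydrolyses the O,O-acetal at C1 while the S,S-acetal at C8, the allylic acetate and the protonated amine are inert, which differentiates the two latent aldehydes.

**Step 9**
Reactants: 13 the C1 aldehyde of step 8; 14 tert-butyl prop-2-enoate
Product: 15 tert-butyl (3RS,6E)-6-(acetoxymethyl)-7-{(2R,3S,4R)-3-[bis(phenylsulfanyl)methyl]-4-[(dimethylamino)methyl]-5-oxooxolan-2-yl}-3-hydroxy-2-methylidenehept-6-enoate (both C1 epimers)
Conditions: DABCO (1 equiv), 14 (5 equiv), 1,4-dioxane/H2O 1:1, rt, 2–4 d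
Reagents that add atoms: none
Why: Morita–Baylis–Hillman reaction of the unhindered aliphatic aldehyde; the C1 carbinol centre forms without control, which is harmless because C1 becomes sp2 in step 12.

**Step 10**
Reactants: 15 the Baylis–Hillman alcohol of step 9
Product: 16 tert-butyl (3RS,6E)-3-acetoxy-6-(acetoxymethyl)-7-{(2R,3S,4R)-3-[bis(phenylsulfanyl)methyl]-4-[(dimethylamino)methyl]-5-oxooxolan-2-yl}-2-methylidenehept-6-enoate
Conditions: AcCl, pyridine, CH2Cl2, −20 to 0 °C
Reagents that add atoms: acetyl chloride, CC(Cl)=O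
Why: Acetylation without a nucleophilic catalyst turns the C1 hydroxyl into the leaving group needed in step 12 without allylic transposition, and restores any C15 acetate lost in step 9.

**Step 11**
Reactants: 16 the Baylis–Hillman acetate of step 10
Product: 17 tert-butyl (3RS,6E)-3-acetoxy-6-(acetoxymethyl)-7-{(2R,3S,4R)-4-[(dimethylamino)methyl]-3-formyl-5-oxooxolan-2-yl}-2-methylidenehept-6-enoate
Conditions: HgCl2, CaCO3, MeCN/H2O 4:1, rt
Reagents that add atoms: water, O
Why: Thiophilic HgCl2 hydrolyses the dithioacetal under buffered neutral conditions that should spare the acetates, the acrylate and the C7 centre, whose trans arrangement on the lactone is also the thermodynamic one.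

**Step 12**
Reactants: 17 the seco aldehyde of step 11
Product: 20 tert-butyl (1(10)E,4E,6R,7R,8R,11R)-15-acetoxy-13-(dimethylamino)-8-hydroxy-12-oxo-6,12-epoxy-germacra-1(10),4-dien-14-oate (ten-membered ring; trans-fused 6,12-lactone), via samarium ketyl 18 (not isolated), via samarium ester enolate 19 (not isolated)
Conditions: SmI2 (3 equiv, 0.1 M in THF), THF, −78 °C, 17 added over 8 h (final 2 mM), then to −20 °C; sat. aq. NH4Cl
Reagents that add atoms: none
Why: Proposed new method: SmI2 reduces the C8 aldehyde to a samarium ketyl radical that adds to the unsubstituted terminus C9 of the tethered 2-(1-acetoxyalkyl)acrylate, a second SmI2 reduces the C10 radical to a samarium ester enolate, and this enolate expels the C1 acetate (E1cB), so that the C8–C9 bond, the C8 carbinol and the C1=C10 double bond arise in one operation. The closest known reaction types are the SmI2 ketyl–acrylate coupling followed by beta-elimination and the radical or SN2' substitution of Morita–Baylis–Hillman acetates, neither of which has been used to close a ten-membered carbocycle. The ten-membered ring closes in the 10-endo-trig mode, the only one open to a nucleophilic ketyl on an acrylate, whose beta-carbon is C9. The new stereocentre C8 is controlled by C7 of the trans-fused lactone: trivalent samarium on the ketyl oxygen is expected to bind the lactone ring oxygen on C6, which holds the C8–O bond anti to H7, and the tether anchored at C6 brings C9 in on the H7 side, which gives 8R. The C1=C10 geometry (ester trans to C2, cis along the ring) follows from allylic strain in the enolate and from the strain of a trans double bond in this ring, so both C1 epimers of 17 converge on one alkene. The step needs aldehyde reduction to outrun acrylate reduction and ring closure to outrun pinacol coupling, which the fast inner-sphere reduction of aldehydes, slow addition at high dilution and the turn imposed by the lactone and the ring-cis C4=C5 bond should secure; the tert-butyl ester keeps the C8 alkoxide from lactonising onto C14.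

**Step 13**
Reactants: 20 the macrocyclic hydroxy ester of step 12
Product: 22 (1(10)E,4E,6R,7S,8R,11R)-15-acetoxy-13-(dimethylamino)-12-oxo-8-(triethylsilyloxy)-6,12-epoxy-germacra-1(10),4-dien-14-oic acid, via bis-silylated ester 21 (not isolated)
Conditions: Et3SiOTf (3 equiv), 2,6-lutidine, CH2Cl2, 0 °C to rt; then pH 7 buffer, THF
Reagents that add atoms: triethylsilyl trifluoromethanesulfonate, CC[Si](CC)(CC)OS(=O)(=O)C(F)(F)F
Why: The silyl triflate silylates the C8 hydroxyl and converts the tert-butyl ester into a silyl ester with loss of isobutene, and mild hydrolysis then frees the acid while the secondary silyl ether stays and keeps O8 from lactonising onto C14.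

**Step 14**
Reactants: 22 the acid of step 13
Product: 24 (1(10)E,4E,6R,7S,8R,11R)-15-acetoxy-13-(dimethylamino)-14-hydroxy-8-(triethylsilyloxy)germacra-1(10),4-dien-12,6-olide, via mixed carbonic anhydride 23 (not isolated)
Conditions: i-BuOCOCl, N-methylmorpholine, THF, −15 °C; then NaBH4, H2O, −15 to 0 °C
Reagents that add atoms: none
Why: A mixed carbonic anhydride is far more electrophilic than the lactone and the acetate, so borohydride should reduce only C14, by 1,2-addition to the beta-substituted enoyl group, to the allylic alcohol.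

**Step 15**
Reactants: 24 the C14 alcohol of step 14
Product: 25 (1(10)E,4E,6R,7S,8R,11R)-15-acetoxy-13-(dimethylamino)-14-(2-methylprop-2-enoyloxy)-8-(triethylsilyloxy)germacra-1(10),4-dien-12,6-olide
Conditions: methacrylic anhydride, Et3N, DMAP (cat.), CH2Cl2, 0 °C
Reagents that add atoms: methacrylic anhydride, CC(=C)C(=O)OC(=O)C(C)=C
Why: DMAP-catalysed acylation of the primary allylic alcohol installs the methacrylate, and the silylated O8 cannot compete.

**Step 16**
Reactants: 25 the silyl ether of step 15
Product: 26 (1(10)E,4E,6R,7R,8R,11R)-15-acetoxy-13-(dimethylamino)-8-hydroxy-14-(2-methylprop-2-enoyloxy)germacra-1(10),4-dien-12,6-olide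
Conditions: HF·pyridine, pyridine, THF, 0 °C to rt
Reagents that add atoms: none
Why: Buffered fluoride cleaves the secondary triethylsilyl ether and should leave both esters, the lactone and the amine intact.

**Step 17**
Reactants: 26 the amino lactone of step 16
Product: 28 the target, (1(10)E,4E,6R,7R,8R)-15-acetoxy-8-hydroxy-14-(2-methylprop-2-enoyloxy)germacra-1(10),4,11(13)-trien-12,6-olide, via trimethylammonium iodide 27 (not isolated)
Conditions: MeI (excess), MeCN, rt; then aq. NaHCO3, CH2Cl2, rt
Reagents that add atoms: none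
Why: Quaternisation of the dimethylamino group followed by mild base induces E1cB (Hofmann-type) loss of trimethylamine from the beta-ammonio lactone, which unmasks the alpha-methylene lactone last, when no nucleophile or reductant remains to attack it.

**Compound list**

1 | 2-(3-chloropropyl)-1,3-dioxolane | ClCCCC1OCCO1 | starting material
2 | [3-(1,3-dioxolan-2-yl)propyl]triphenylphosphonium iodide | C1COC(CCC[P+](c2ccccc2)(c2ccccc2)c2ccccc2)O1.[I-] | intermediate
3 | 4-(1,3-dioxolan-2-yl)-2-(triphenyl-λ5-phosphanylidene)butanal | O=CC(CCC1OCCO1)=P(c1ccccc1)(c1ccccc1)c1ccccc1 | intermediate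
4 | (S)-5-(hydroxymethyl)furan-2(5H)-one | OC[C@H]1OC(=O)C=C1 | starting material
5 | (S)-5-[(triethylsilyloxy)methyl]furan-2(5H)-one | CC[Si](CC)(CC)OC[C@H]1OC(=O)C=C1 | intermediate
6 | bis(phenylsulfanyl)methane | C(Sc1ccccc1)Sc1ccccc1 | starting material
7 | lithium lactone enolate (C7 set, C11 enolate) | CC[Si](CC)(CC)OC[C@H]1OC(O[Li])=C[C@@H]1C(Sc1ccccc1)Sc1ccccc1 | intermediate
8 | (3R,4S,5S)-4-[bis(phenylsulfanyl)methyl]-3-[(dimethylamino)methyl]-5-[(triethylsilyloxy)methyl]oxolan-2-one | CC[Si](CC)(CC)OC[C@H]1OC(=O)[C@@H](CN(C)C)[C@@H]1C(Sc1ccccc1)Sc1ccccc1 | intermediate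
9 | (2S,3S,4R)-3-[bis(phenylsulfanyl)methyl]-4-[(dimethylamino)methyl]-5-oxooxolane-2-carbaldehyde | O=C[C@H]1OC(=O)[C@@H](CN(C)C)[C@@H]1C(Sc1ccccc1)Sc1ccccc1 | intermediate
10 | (2E)-enal: C4 carries CHO (C15) and the 2-(1,3-dioxolan-2-yl)ethyl chain, C5 carries the (2R,3S,4R)-lactone | O1CCOC1CC/C(C=O)=C\[C@H]2OC(=O)[C@@H](CN(C)C)[C@@H]2C(Sc3ccccc3)Sc3ccccc3 | intermediate
11 | allylic alcohol from 10 (C15 hydroxymethyl, 4E) | O1CCOC1CC/C(CO)=C\[C@H]2OC(=O)[C@@H](CN(C)C)[C@@H]2C(Sc3ccccc3)Sc3ccccc3 | intermediate
12 | C15 acetate of 11 | O1CCOC1CC/C(COC(C)=O)=C\[C@H]2OC(=O)[C@@H](CN(C)C)[C@@H]2C(Sc3ccccc3)Sc3ccccc3 | intermediate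
13 | (4E)-4-(acetoxymethyl)-5-{(2R,3S,4R)-3-[bis(phenylsulfanyl)methyl]-4-[(dimethylamino)methyl]-5-oxooxolan-2-yl}pent-4-enal | O=CCC/C(COC(C)=O)=C\[C@H]1OC(=O)[C@@H](CN(C)C)[C@@H]1C(Sc2ccccc2)Sc2ccccc2 | intermediate
14 | tert-butyl prop-2-enoate | C=CC(=O)OC(C)(C)C | starting material
15 | Baylis–Hillman alcohol (C1 epimers, 4E, 6R,7S,11R) | C=C(C(=O)OC(C)(C)C)C(O)CC/C(COC(C)=O)=C\[C@H]1OC(=O)[C@@H](CN(C)C)[C@@H]1C(Sc2ccccc2)Sc2ccccc2 | intermediate
16 | Baylis–Hillman acetate (C1 epimers) | C=C(C(=O)OC(C)(C)C)C(OC(C)=O)CC/C(COC(C)=O)=C\[C@H]1OC(=O)[C@@H](CN(C)C)[C@@H]1C(Sc2ccccc2)Sc2ccccc2 | intermediate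
17 | seco aldehyde (C8 formyl on the lactone, C1 epimers) | C=C(C(=O)OC(C)(C)C)C(OC(C)=O)CC/C(COC(C)=O)=C\[C@H]1OC(=O)[C@@H](CN(C)C)[C@@H]1C=O | intermediate
18 | samarium ketyl radical at C8 | C=C(C(=O)OC(C)(C)C)C(OC(C)=O)CC/C(COC(C)=O)=C\[C@H]1OC(=O)[C@@H](CN(C)C)[C@@H]1[CH]O[Sm](I)I | intermediate
19 | cyclised samarium ester enolate (C8 alkoxide, C1 acetate still present) | CC(C)(C)OC(O[Sm](I)I)=C1C(OC(C)=O)CC/C(COC(C)=O)=C\[C@H]2OC(=O)[C@@H](CN(C)C)[C@@H]2[C@H](O[Sm](I)I)C1 | intermediate
20 | macrocyclic hydroxy tert-butyl ester (1(10)E,4E,6R,7R,8R,11R) | CC(C)(C)OC(=O)/C1=C/CC/C(COC(C)=O)=C\[C@H]2OC(=O)[C@@H](CN(C)C)[C@@H]2[C@H](O)C1 | intermediate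
21 | triethylsilyl ester with C8 triethylsilyl ether | CC[Si](CC)(CC)OC(=O)/C1=C/CC/C(COC(C)=O)=C\[C@H]2OC(=O)[C@@H](CN(C)C)[C@@H]2[C@H](O[Si](CC)(CC)CC)C1 | intermediate
22 | C14 carboxylic acid with C8 triethylsilyl ether (6R,7S,8R,11R) | OC(=O)/C1=C/CC/C(COC(C)=O)=C\[C@H]2OC(=O)[C@@H](CN(C)C)[C@@H]2[C@H](O[Si](CC)(CC)CC)C1 | intermediate
23 | isobutyl carbonic mixed anhydride of 22 | CC(C)COC(=O)OC(=O)/C1=C/CC/C(COC(C)=O)=C\[C@H]2OC(=O)[C@@H](CN(C)C)[C@@H]2[C@H](O[Si](CC)(CC)CC)C1 | intermediate
24 | C14 allylic alcohol with C8 triethylsilyl ether | OC/C1=C/CC/C(COC(C)=O)=C\[C@H]2OC(=O)[C@@H](CN(C)C)[C@@H]2[C@H](O[Si](CC)(CC)CC)C1 | intermediate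
25 | C14 methacrylate with C8 triethylsilyl ether | C=C(C)C(=O)OC/C1=C/CC/C(COC(C)=O)=C\[C@H]2OC(=O)[C@@H](CN(C)C)[C@@H]2[C@H](O[Si](CC)(CC)CC)C1 | intermediate
26 | dimethylamine-masked target (6R,7R,8R,11R) | C=C(C)C(=O)OC/C1=C/CC/C(COC(C)=O)=C\[C@H]2OC(=O)[C@@H](CN(C)C)[C@@H]2[C@H](O)C1 | intermediate
27 | trimethylammonium iodide of 26 | C=C(C)C(=O)OC/C1=C/CC/C(COC(C)=O)=C\[C@H]2OC(=O)[C@@H](C[N+](C)(C)C)[C@@H]2[C@H](O)C1.[I-] | intermediate
28 | CNP0313792.2 | C=C(C)C(=O)OC/C1=C/CC/C(COC(C)=O)=C\[C@H]2OC(=O)C(=C)[C@@H]2[C@H](O)C1 | target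

**Step count:** 17 steps in total. The longest linear sequence is 15 steps (steps 3–17, from 4 to 28); steps 1–2 form the branch to ylide 3.

**Steps most likely to fail**

1. Step 12 (the step proposed as new). Intermolecular pinacol coupling or simple reduction of the aldehyde may outrun the ten-membered ring closure. Facial selectivity at C8 may also be poor, or reversed, if the samarium ketyl is not held by the lactone oxygen. The fallback uses known chemistry, sets out from 17 and returns at 20, and moves the C8 configuration to a ketone reduction. Pinnick oxidation (NaClO2, NaH2PO4, 2-methylbut-2-ene) gives the carboxylic acid F1. (PhSe)2 and PBu3 give the Se-phenyl selenoester F2. Bu3SnH and AIBN in refluxing benzene at high dilution generate the C8 acyl radical, whose 10-endo addition to the acrylate terminus (a known acyl-radical macrocyclisation) gives the ten-membered keto ester F3 with C10–H and the C1 acetate retained. Luche reduction with hydride attack from the ring periphery gives the hydroxy ester F4. DBU then eliminates acetic acid by E1cB to give 20.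

2. Step 14. Hydride may add 1,4 to the activated enoyl group, or the lactone may open. The fallback passes through the aldehyde oxidation level, sets out from 22 and returns at 24. EtSH, EDC·HCl and DMAP give the S-ethyl thioester F5. Et3SiH with Pd/C (palladium on carbon; Fukuyama reduction) gives the enal F6. Luche reduction (NaBH4, CeCl3·7H2O) then gives 24.

3. Step 4. The lithiated dithioacetal may add 1,2 instead of 1,4, and C-aminomethylation of the enolate may be incomplete. The fallback is a radical route that sets out from 5 and returns at 8. Benzophenone-sensitised photoaddition of methanol (hydroxymethyl radical, anti to the C5 substituent) gives the hydroxymethyl lactone F7. Dess–Martin periodinane gives the aldehyde F8. PhSSiMe3 with ZnI2 gives the dithioacetal F9. LiN(i-Pr)2 followed by Eschenmoser's salt then gives 8.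

**Further compounds**

F1 | step 12 | C8 carboxylic acid from 17 | C=C(C(=O)OC(C)(C)C)C(OC(C)=O)CC/C(COC(C)=O)=C\[C@H]1OC(=O)[C@@H](CN(C)C)[C@@H]1C(=O)O
F2 | step 12 | Se-phenyl selenoester of F1 | C=C(C(=O)OC(C)(C)C)C(OC(C)=O)CC/C(COC(C)=O)=C\[C@H]1OC(=O)[C@@H](CN(C)C)[C@@H]1C(=O)[Se]c1ccccc1
F3 | step 12 | ten-membered 8-keto ester (C10–H, C1 acetate retained) | CC(C)(C)OC(=O)C1C(OC(C)=O)CC/C(COC(C)=O)=C\[C@H]2OC(=O)[C@@H](CN(C)C)[C@@H]2C(=O)C1
F4 | step 12 | ten-membered (8R)-hydroxy ester (C10–H, C1 acetate retained) | CC(C)(C)OC(=O)C1C(OC(C)=O)CC/C(COC(C)=O)=C\[C@H]2OC(=O)[C@@H](CN(C)C)[C@@H]2[C@H](O)C1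
F5 | step 14 | S-ethyl thioester of 22 | CCSC(=O)/C1=C/CC/C(COC(C)=O)=C\[C@H]2OC(=O)[C@@H](CN(C)C)[C@@H]2[C@H](O[Si](CC)(CC)CC)C1
F6 | step 14 | C14 enal | O=C/C1=C/CC/C(COC(C)=O)=C\[C@H]2OC(=O)[C@@H](CN(C)C)[C@@H]2[C@H](O[Si](CC)(CC)CC)C1
F7 | step 4 | (4R,5S)-4-(hydroxymethyl)-5-[(triethylsilyloxy)methyl]oxolan-2-one | CC[Si](CC)(CC)OC[C@H]1OC(=O)C[C@@H]1CO
F8 | step 4 | trans-4-formyl-5-[(triethylsilyloxy)methyl]oxolan-2-one | CC[Si](CC)(CC)OC[C@H]1OC(=O)C[C@@H]1C=O
F9 | step 4 | trans-4-[bis(phenylsulfanyl)methyl]-5-[(triethylsilyloxy)methyl]oxolan-2-one | CC[Si](CC)(CC)OC[C@H]1OC(=O)C[C@@H]1C(Sc1ccccc1)Sc1ccccc1
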